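## Retrosynthetic overview

1. Target 14 ⇒ O‑methyl tetronate 12; the methyl ether is removed last with chloride.
2. (E)‑C5=C1' alkene ⇒ anti‑selective vinylogous Mukaiyama aldol of silyloxyfuran 9 with α‑methyl aldehyde 6, then stereospecific anti‑dehydration (anti aldol → E alkene).
3. The single stereocentre (S) ⇒ enantioselective organocatalytic conjugate reduction of the (E)‑2‑methyl enal 5, with the α‑centre set by protonation.
4. Enal 5 ⇒ (2E,6E)‑farnesyl chloride 1 by terminal SeO2 allylic oxidation and carbonylative Stille coupling with 3‑furylstannane 4.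
5. Rings: none is built. The furan arrives with 4 (step 2) and the butenolide with 7 (steps 4 to 6).

Assumption: the SMILES is read as written, so the exocyclic alkene is E (side chain cis to C4–OH) and the methyl‑bearing centre is S; 1, 4 and 7 are taken as catalogue compounds.

## Route

Step 1
Reactants: 1 (2E,6E)-farnesyl chloride [(2E,6E)-1-chloro-3,7,11-trimethyldodeca-2,6,10-triene]
Product: 3 (2E,6E,10E)-12-chloro-2,6,10-trimethyldodeca-2,6,10-trienal, via chloro-alcohol 2 (not isolated)
Conditions: SeO2 (0.3 equiv), t-BuOOH (2.5 equiv, decane solution), salicylic acid (0.1 equiv), CH2Cl2, 0 °C to rt; then MnO2 (10 equiv), CH2Cl2, rt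
Reagents that add atoms: tert-butyl hydroperoxide CC(C)(C)OO (oxygen passed on through SeO2, O=[Se]=O)
Why: Sharpless-type SeO2/t-BuOOH allylic oxidation (ene reaction, then [2,3]-shift) attacks the electron-richest terminal alkene, remote from the deactivating allylic chloride, at its E-methyl group, and MnO2 then oxidises the allylic alcohol to the (E)-enal without touching the chloride.

Step 2
Reactants: 3 (2E,6E,10E)-12-chloro-2,6,10-trimethyldodeca-2,6,10-trienal; 4 tributyl(furan-3-yl)stannane
Product: 5 (2E,6E,10E)-13-(furan-3-yl)-2,6,10-trimethyl-13-oxotrideca-2,6,10-trienal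
Conditions: Pd2(dba)3 (2 mol%), PPh3 (8 mol%), CO (3 atm), THF, 50 °C
Reagents that add atoms: carbon monoxide [C-]#[O+]
Why: Carbonylative Stille coupling of an allylic chloride (oxidative addition to zerovalent palladium, CO insertion, transmetalation from tin) gives the β,γ-unsaturated 3-furyl ketone at the primary allyl terminus with the E-alkene retained and no shift into conjugation, the way egomaketone-type furyl ketones are made; the enal is a spectator under these neutral conditions.

Step 3
Reactants: 5 (2E,6E,10E)-13-(furan-3-yl)-2,6,10-trimethyl-13-oxotrideca-2,6,10-trienal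
Product: 6 (2S,6E,10E)-13-(furan-3-yl)-2,6,10-trimethyl-13-oxotrideca-6,10-dienal
Conditions: (S)-N1,N1-diethyl-3,3-dimethylbutane-1,2-diamine·CF3SO3H (20 mol%), diethyl 2,6-dimethyl-1,4-dihydropyridine-3,5-dicarboxylate (1.1 equiv), CHCl3, 0 °C; short silica plug, used at once
Reagents that add atoms: none
Why: Proposed new method: the primary amine condenses with the α-branched enal to an s-trans iminium ion that takes hydride from the Hantzsch ester at C3 (no stereocentre there) and so gives the (E)-enamine only, which the pendant Et2NH+ arm protonates at C2 from one face before the enamine can isomerise, setting the 2S centre; the closest known reactions are iminium-type organocatalytic transfer hydrogenation of β,β-disubstituted enals with Hantzsch esters (stereocentre at the β-carbon by hydride delivery) and primary-amine-catalysed conjugate additions to α-substituted acroleins that end in enantioselective enamine protonation, whereas an α-methyl-β-alkyl enal whose only stereocentre arises by protonation after hydride transfer has no established precedent.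

Step 4
Reactants: 7 3-methyltetronic acid [4-hydroxy-3-methylfuran-2(5H)-one]
Product: 8 4-methoxy-3-methylfuran-2(5H)-one
Conditions: Me2SO4 (1.2 equiv), K2CO3 (1.5 equiv), acetone, reflux
Reagents that add atoms: dimethyl sulfate COS(=O)(=O)OC
Why: O-alkylation of the vinylogous acid with a hard methylating agent (Williamson-type) gives the 4-methoxy-2(5H)-furanone regioisomer as the main product; methyl is the smallest O4 group and so costs the later E-alkene the least strain.

Step 5
Reactants: 8 4-methoxy-3-methylfuran-2(5H)-one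
Product: 9 triethyl[(4-methoxy-3-methylfuran-2-yl)oxy]silane
Conditions: Et3SiOSO2CF3 (1.2 equiv), Et3N (1.5 equiv), CH2Cl2, 0 °C
Reagents that add atoms: triethylsilyl trifluoromethanesulfonate CC[Si](CC)(CC)OS(=O)(=O)C(F)(F)F
Why: Soft enolisation (silyl triflate and amine) removes the C5 proton of the butenolide and gives the aromatic 2-silyloxyfuran, the standard salt-free nucleophile for vinylogous Mukaiyama aldol reactions.

Step 6
Reactants: 6 (2S,6E,10E)-13-(furan-3-yl)-2,6,10-trimethyl-13-oxotrideca-6,10-dienal; 9 triethyl[(4-methoxy-3-methylfuran-2-yl)oxy]silane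
Product: 11 (5R)-5-[(1R,2S,6E,10E)-13-(furan-3-yl)-1-hydroxy-2,6,10-trimethyl-13-oxotrideca-6,10-dien-1-yl]-4-methoxy-3-methylfuran-2(5H)-one, via triethylsilyl ether 10 (not isolated)
Conditions: n-Bu4N[Ph3SiF2] (10 mol%), THF, −78 °C; then aq. citric acid, THF/MeOH, 0 °C
Reagents that add atoms: none
Why: Fluoride-initiated vinylogous Mukaiyama aldol addition, in which the naked furanolate attacks the aldehyde through an open transition state with the two oxygens anti and so gives the 5,1'-anti (like) aldol, while −78 °C and the absence of metal enolate leave the C2' centre and the β,γ-enone untouched; C5 and C1' are relative centres erased in step 7, so the 5S,1'S anti partner (other aldehyde face) converges.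

Step 7
Reactants: 11 (5R)-5-[(1R,2S,6E,10E)-13-(furan-3-yl)-1-hydroxy-2,6,10-trimethyl-13-oxotrideca-6,10-dien-1-yl]-4-methoxy-3-methylfuran-2(5H)-one
Product: 12 (5E)-5-[(2S,6E,10E)-13-(furan-3-yl)-2,6,10-trimethyl-13-oxotrideca-6,10-dien-1-ylidene]-4-methoxy-3-methylfuran-2(5H)-one
Conditions: PPh3 (1.5 equiv), diethyl azodicarboxylate (1.5 equiv), THF, −20 to 0 °C
Reagents that add atoms: none
Why: Mitsunobu-type dehydration, in which the alcohol becomes an alkoxyphosphonium leaving group and the hydrazide anion removes the acidic C5–H in a concerted anti (E2) β-elimination, so the anti aldol gives the (E)-ylidene (side chain cis to C4) that thermodynamic E1cB dehydrations do not give; C2' is not involved.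

Step 8
Reactants: 12 (5E)-5-[(2S,6E,10E)-13-(furan-3-yl)-2,6,10-trimethyl-13-oxotrideca-6,10-dien-1-ylidene]-4-methoxy-3-methylfuran-2(5H)-one
Product: 14 (5E)-5-[(2S,6E,10E)-13-(furan-3-yl)-2,6,10-trimethyl-13-oxotrideca-6,10-dien-1-ylidene]-4-hydroxy-3-methylfuran-2(5H)-one, via lithium tetronate 13 (not isolated)
Conditions: LiCl (10 equiv), DMSO, 60 °C; then 0.5 M HCl to pH 3, 0 °C
Reagents that add atoms: none
Why: Krapcho-type SN2 demethylation of the vinylogous methyl ester by chloride under neutral conditions frees the tetronic acid as its lithium salt, which resists addition–elimination and so keeps the E-alkene, the S centre and the β,γ-enone, and cold acidification gives the target.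

## Compound list

1 | (2E,6E)-1-chloro-3,7,11-trimethyldodeca-2,6,10-triene (farnesyl chloride) | CC(C)=CCC/C(C)=C/CC/C(C)=C/CCl | starting material
2 | (2E,6E,10E)-12-chloro-2,6,10-trimethyldodeca-2,6,10-trien-1-ol | OC/C(C)=C/CC/C(C)=C/CC/C(C)=C/CCl | intermediate
3 | (2E,6E,10E)-12-chloro-2,6,10-trimethyldodeca-2,6,10-trienal | O=C/C(C)=C/CC/C(C)=C/CC/C(C)=C/CCl | intermediate
4 | tributyl(furan-3-yl)stannane | CCCC[Sn](CCCC)(CCCC)c1ccoc1 | starting material
5 | (2E,6E,10E)-13-(furan-3-yl)-2,6,10-trimethyl-13-oxotrideca-2,6,10-trienal | O=C/C(C)=C/CC/C(C)=C/CC/C(C)=C/CC(=O)c1ccoc1 | intermediate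
6 | (2S,6E,10E)-13-(furan-3-yl)-2,6,10-trimethyl-13-oxotrideca-6,10-dienal | O=C[C@@H](C)CCC/C(C)=C/CC/C(C)=C/CC(=O)c1ccoc1 | intermediate
7 | 4-hydroxy-3-methylfuran-2(5H)-one (3-methyltetronic acid) | OC1=C(C)C(=O)OC1 | starting material
8 | 4-methoxy-3-methylfuran-2(5H)-one | COC1=C(C)C(=O)OC1 | intermediate
9 | triethyl[(4-methoxy-3-methylfuran-2-yl)oxy]silane | CC[Si](CC)(CC)Oc1occ(OC)c1C | intermediate
10 | (5R)-5-[(1R,2S,6E,10E)-13-(furan-3-yl)-2,6,10-trimethyl-13-oxo-1-(triethylsilyloxy)trideca-6,10-dien-1-yl]-4-methoxy-3-methylfuran-2(5H)-one | COC1=C(C)C(=O)O[C@@H]1[C@H](O[Si](CC)(CC)CC)[C@@H](C)CCC/C(C)=C/CC/C(C)=C/CC(=O)c1ccoc1 | intermediate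
11 | (5R)-5-[(1R,2S,6E,10E)-13-(furan-3-yl)-1-hydroxy-2,6,10-trimethyl-13-oxotrideca-6,10-dien-1-yl]-4-methoxy-3-methylfuran-2(5H)-one (anti aldol; the 5S,1'S anti isomer behaves the same) | COC1=C(C)C(=O)O[C@@H]1[C@H](O)[C@@H](C)CCC/C(C)=C/CC/C(C)=C/CC(=O)c1ccoc1 | intermediate
12 | (5E)-5-[(2S,6E,10E)-13-(furan-3-yl)-2,6,10-trimethyl-13-oxotrideca-6,10-dien-1-ylidene]-4-methoxy-3-methylfuran-2(5H)-one | CC1=C(OC)/C(=C\[C@@H](C)CCC/C(C)=C/CC/C(C)=C/CC(=O)c2ccoc2)OC1=O | intermediate
13 | lithium (5E)-5-[(2S,6E,10E)-13-(furan-3-yl)-2,6,10-trimethyl-13-oxotrideca-6,10-dien-1-ylidene]-3-methyl-2-oxo-2,5-dihydrofuran-4-olate | [Li+].CC1=C([O-])/C(=C\[C@@H](C)CCC/C(C)=C/CC/C(C)=C/CC(=O)c2ccoc2)OC1=O | intermediate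
14 | (5E)-5-[(2S,6E,10E)-13-(furan-3-yl)-2,6,10-trimethyl-13-oxotrideca-6,10-dien-1-ylidene]-4-hydroxy-3-methylfuran-2(5H)-one (CNP0178778.1) | CC1=C(O)/C(=C\[C@@H](C)CCC/C(C)=C/CC/C(C)=C/CC(=O)c2ccoc2)OC1=O | target

## Step count and risks

Total steps: 8. Longest linear sequence: 6 (steps 1, 2, 3, 6, 7, 8). Steps 4 and 5 make the tetronate partner.

Steps most likely to fail:

Step 3 (the proposed new reaction). The risks are: moderate ee if enamine E/Z equilibration competes with protonation; slow racemisation of 6 through the same enamine; loss of catalyst by reductive amination; and an unproven sense of induction. The 2S assignment is a prediction, to be confirmed by correlation on the first run; if 2R is found, the D-tert-leucine-derived antipode of the catalyst is used. The fallback is known chemistry on a different catalytic principle and runs from 5 back to 6. It is the flavin-dependent ene-reductase reduction of (E)-2-methyl-2-enals (Old Yellow Enzyme family, for example OYE2 or OYE3 from Saccharomyces, with NADP+, glucose and glucose dehydrogenase for recycling, phosphate buffer pH 7, t-BuOMe as second phase, 30 °C). This enzyme family is reported to give the (S)-2-methyl aldehydes, by flavin hydride to C3 and tyrosine proton to C2 with no enamine involved. The two-phase medium limits racemisation of 6. This fallback makes no compound outside the list (F0).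

Step 6. The anti:syn ratio of the aldol becomes the E:Z ratio of the alkene. The 4-methoxy group next to the reacting carbon may lower the anti preference seen with simple silyloxyfurans, and a basic fluoride source could erode the C2' centre. The fallback runs from 6 and 9 to 12 and reverses both stereochemical elements. A Lewis-acid vinylogous Mukaiyama aldol (BF3·OEt2, CH2Cl2, −78 °C, non-basic) gives the (5S,1'R,2'S) 5,1'-syn aldol F1. This is then dehydrated by a syn elimination with Burgess reagent (benzene, 50 °C) through the triethylammonium N-(methoxycarbonyl)sulfamate ester F2, an intramolecular syn process. Syn aldol plus syn elimination gives the same (E)-ylidene 12.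

Step 7. The E product is the more strained isomer (4-OMe against the C2' branch), so stepwise E1cB loss of the activated alcohol could compete with the concerted anti elimination and leak to the Z-alkene. The fallback runs from 11 (any diastereomer mixture) to 12 and gives up stereospecific elimination. MsCl and Et3N give the mesylate F3, and DBU then gives by E1cB the thermodynamic (5Z)-ylidene F4. Triplet-sensitised E/Z photoisomerisation (thioxanthone 10 mol%, 405 nm, MeCN; the furyl ketone is not excited) gives a photostationary mixture. Compound 12 is separated from it by HPLC and F4 is recycled.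

## Further compounds

F0 | step 3 | none | none
F1 | step 6 | (5S)-5-[(1R,2S,6E,10E)-13-(furan-3-yl)-1-hydroxy-2,6,10-trimethyl-13-oxotrideca-6,10-dien-1-yl]-4-methoxy-3-methylfuran-2(5H)-one | COC1=C(C)C(=O)O[C@H]1[C@H](O)[C@@H](C)CCC/C(C)=C/CC/C(C)=C/CC(=O)c1ccoc1
F2 | step 6 | triethylammonium salt of the N-(methoxycarbonyl)sulfamate ester of F1 | COC1=C(C)C(=O)O[C@H]1[C@H](OS(=O)(=O)[N-]C(=O)OC)[C@@H](C)CCC/C(C)=C/CC/C(C)=C/CC(=O)c1ccoc1.CC[NH+](CC)CC
F3 | step 7 | (1R,2S,6E,10E)-13-(furan-3-yl)-1-[(2R)-3-methoxy-4-methyl-5-oxo-2,5-dihydrofuran-2-yl]-2,6,10-trimethyl-13-oxotrideca-6,10-dien-1-yl methanesulfonate | COC1=C(C)C(=O)O[C@@H]1[C@H](OS(C)(=O)=O)[C@@H](C)CCC/C(C)=C/CC/C(C)=C/CC(=O)c1ccoc1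
F4 | step 7 | (5Z)-5-[(2S,6E,10E)-13-(furan-3-yl)-2,6,10-trimethyl-13-oxotrideca-6,10-dien-1-ylidene]-4-methoxy-3-methylfuran-2(5H)-one | CC1=C(OC)/C(=C/[C@@H](C)CCC/C(C)=C/CC/C(C)=C/CC(=O)c2ccoc2)OC1=O
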